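A direct plan would convert methyl vanillate A1 into its 5-prenyl derivative A2 (O-propargylation, semi-hydrogenation, Claisen rearrangement) and cap the phenol with TIPS. It would then condense this ester with methyl methoxyacetate A3 to the β-keto ester A4, fuse A4 with phloroglucinol A5 near 240 °C (Mentzer pyrone synthesis) to the silylated flavone A6, and desilylate.
Its weakest steps would be:
- The thermal fusion of A4 with A5: the whole carbon inventory, with a heat- and acid-sensitive ortho-prenyl aryl silyl ether, would meet the harshest step last, on an α-substituted, electron-rich aroylacetate of the kind that reacts poorly.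
- The installation of one prenyl group in three operations with a redox change: this builds a single C–C bond.
- The crossed Claisen condensation to A4: it needs a large excess of amide base and competes with self-condensation of A3.

Retrosynthetic overview
- Ring C would be bought, not made: comenic acid supplies O1, C2, C3–O, C4=O, C4a and C8a, and its carboxyl carbon becomes C5. Its only hydroxyl is methylated to the 3-OMe, so no differentiation among phenols is ever needed.
- Ring B would be joined to C2 by Negishi coupling of a bromopyranone, and its prenyl group would come from a single C-alkylation.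
- Ring A would be built last in one operation from the pyranonyl diazo ketone and an alkoxyacetylene (Wolff shift, [2+2], 4π opening, 6π electrocyclization, tautomerisation), forming C8–C8a, C5–C6, C7–C8 and C4a–C5. This sequence delivers exactly the ring A pattern of the target: oxygen on C5, C7 and C8a, hydrogen on C6 and C8.
- No step would exceed about 100 °C and none would be acidic.

Key step: step 9

Remarks: comenic acid, 4-bromo-2-methoxyphenol, prenyl bromide, 2-(trimethylsilyl)ethanol and trichloroethylene are taken as commercial. Positions of the final skeleton are given in flavone numbering (O1, C2–C4, C4a, C5–C8, C8a; ring B primed); names of pyranones use pyranone locants. Ar = 3-methoxy-5-(3-methylbut-2-enyl)-4-(triisopropylsilyloxy)phenyl.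

Step 1
Reactants: 1 4-bromo-2-methoxyphenol; 2 1-bromo-3-methylbut-2-ene (prenyl bromide)
Product: 4 4-bromo-2-methoxy-6-(3-methylbut-2-enyl)phenol, via sodium phenoxide 3 (not isolated)
Conditions: NaH (1.05 equiv), toluene, 0 °C → rt; 2 (1.1 equiv), rt, 16 h
Reagents that add atoms: none
Why: ortho-C-alkylation of a sodium phenoxide held as a contact ion pair in a non-polar solvent: the shielded oxygen leaves the ring carbons as nucleophiles, the para carbon carries bromine and one ortho carbon the methoxy group, so only C6 can be alkylated, and SN2 attack at the primary carbon of 2 keeps the prenyl group linear.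

Step 2
Reactants: 4 4-bromo-2-methoxy-6-(3-methylbut-2-enyl)phenol
Product: 5 [4-bromo-2-methoxy-6-(3-methylbut-2-enyl)phenoxy]triisopropylsilane
Conditions: TIPSOTf (1.2 equiv), 2,6-lutidine (2 equiv), CH2Cl2, 0 °C → rt
Reagents that add atoms: triisopropylsilyl trifluoromethanesulfonate, CC(C)[Si](C(C)C)(C(C)C)OS(=O)(=O)C(F)(F)F
Why: silyl ether formation: the phenol sits between methoxy and prenyl groups and needs the reactive triflate, the lutidine buffer excludes acid that could close the phenol onto the prenyl double bond, and TIPS is chosen because it should withstand butyllithium, the saponification and the ketene chemistry.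

Step 3
Reactants: 6 comenic acid (5-hydroxy-4-oxo-4H-pyran-2-carboxylic acid)
Product: 7 6-bromo-5-hydroxy-4-oxo-4H-pyran-2-carboxylic acid
Conditions: Br2 (1.05 equiv), H2O, 0 °C → rt
Reagents that add atoms: bromine, BrBr
Why: electrophilic bromination of an enol: pyranone C6 is the β-carbon of the C5 enol and the only ring position activated by the hydroxyl, whereas C3 lies beside the carboxyl group, so bromine should enter only at C6, the future C2 of the flavone.

Step 4
Reactants: 7 6-bromo-5-hydroxy-4-oxo-4H-pyran-2-carboxylic acid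
Product: 8 methyl 6-bromo-5-methoxy-4-oxo-4H-pyran-2-carboxylate
Conditions: MeI (3 equiv), K2CO3 (2.5 equiv), DMF, rt
Reagents that add atoms: iodomethane, CI
Why: Williamson methylation of the carboxylate and of the enolate in one operation: the enol oxygen, the only hydroxyl present, becomes the 3-OMe of the target, so no later differentiation among phenols is needed.

Step 5
Reactants: 5 [4-bromo-2-methoxy-6-(3-methylbut-2-enyl)phenoxy]triisopropylsilane; 8 methyl 6-bromo-5-methoxy-4-oxo-4H-pyran-2-carboxylate
Product: 11 methyl 6-Ar-5-methoxy-4-oxo-4H-pyran-2-carboxylate, via aryllithium 9 (not isolated), via arylzinc chloride 10 (not isolated)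
Conditions: 5 (1.2 equiv), n-BuLi (1.2 equiv), THF, −78 °C; ZnCl2 (1.3 equiv), −78 → 0 °C; 8 (1.0 equiv), Pd(PPh3)4 (4 mol %), rt → 45 °C
Reagents that add atoms: none
Why: Negishi coupling: bromine–lithium exchange at −78 °C should outrun proton transfer, the zinc reagent tolerates the ester and the pyranone carbonyl, and the C–Br bond of 8, a vinylogous acyl bromide, undergoes oxidative addition readily, so the C2–C1' bond forms at the carbon that bromination marked.

Step 6
Reactants: 11 methyl 6-Ar-5-methoxy-4-oxo-4H-pyran-2-carboxylate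
Product: 12 6-Ar-5-methoxy-4-oxo-4H-pyran-2-carboxylic acid
Conditions: LiOH·H2O (1.5 equiv), THF/H2O 3:1, 0 °C; 1 M HCl to pH 3 at 0 °C
Reagents that add atoms: lithium hydroxide, [Li+].[OH-]
Why: saponification: the ester on the electron-poor pyranone should be cleaved at 0 °C faster than hydroxide adds to the ring (pyranone C6 is shielded by the aryl group), the hindered aryl TIPS ether is left alone, and the brief cold acidification spares the prenyl group.

Step 7
Reactants: 12 6-Ar-5-methoxy-4-oxo-4H-pyran-2-carboxylic acid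
Product: 14 2-(diazoacetyl)-6-Ar-5-methoxy-4H-pyran-4-one, via ethyl carbonic anhydride 13 (not isolated)
Conditions: ClCO2Et (1.1 equiv), Et3N (1.1 equiv), THF, −15 °C; CH2N2 (2.5 equiv, Et2O), 0 °C, 2 h; excess CH2N2 purged with N2
Reagents that add atoms: diazomethane, C=[N+]=[N-]
Why: acylation of diazomethane by a mixed carbonic anhydride (first stage of the Arndt–Eistert sequence): the ethyl carbonate leaving group acts as the base, so no hydrogen chloride forms that could add to the prenyl double bond or turn the diazo ketone into a chloromethyl ketone.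

Step 8
Reactants: 15 2-(trimethylsilyl)ethanol; 16 trichloroethylene
Product: 21 [2-(ethynyloxy)ethyl]trimethylsilane, via potassium alkoxide 17 (not isolated), via dichlorovinyl ether 18 (not isolated), via chloroalkynyl ether 19 (not isolated), via lithium alkoxyacetylide 20 (not isolated)
Conditions: KH (2 equiv), THF, 0 °C; 16 (1.05 equiv), −50 °C → rt; n-BuLi (2.3 equiv), −78 → −40 °C; MeOH, −78 °C; distillation under reduced pressure, stored cold
Reagents that add atoms: none
Why: alkynyl ether synthesis from trichloroethylene: net vinylic substitution by alkoxide 17 gives 18, n-BuLi removes HCl to give 19 and then exchanges its chlorine for lithium, and protonation of 20 frees the terminal ynol ether, whose 2-silylethyl group survives all of this and can later be removed with fluoride.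

Step 9
Reactants: 14 2-(diazoacetyl)-6-Ar-5-methoxy-4H-pyran-4-one; 21 [2-(ethynyloxy)ethyl]trimethylsilane
Product: 26 5-hydroxy-3-methoxy-2-Ar-7-[2-(trimethylsilyl)ethoxy]chromen-4-one, via pyranonylketene 22 (not isolated), via alkoxycyclobutenone 23 (not isolated), via dienylketene 24 (not isolated), via cyclohexadienone 25 (not isolated)
Conditions: 21 (3 equiv), ClCH2CH2Cl (0.2 M), 405 nm LED, 20 °C, Ar, until N2 evolution stops; excess 21 evaporated; toluene, 100 °C, 2 h, dark
Reagents that add atoms: none
Why: Violet light should excite only the diazo ketone (the aryl pyranone absorbs at shorter wavelength), nitrogen is lost and C8a migrates from the acyl carbon to the diazo carbon (Wolff rearrangement), giving ketene 22 with the C8–C8a bond in place and the former carboxyl carbon as the ketene carbon, the future C5. The electron-rich alkyne 21 then adds in a regioselective [2+2] cycloaddition, its nucleophilic CH terminus bonding to the ketene carbon (C5–C6) and its oxygen-bearing carbon to the α-carbon (C7–C8), to give cyclobutenone 23; on heating, reversible conrotatory 4π opening gives dienylketene 24, and the isomer with the pyranone turned inward closes ring A by thermal disrotatory 6π electrocyclization onto the unsubstituted pyranone CH (C4a–C5), the only terminus available. Dienone 25 tautomerises at once, its C4a hydrogen lying between two carbonyl groups, so ring A becomes aromatic and the one transient stereocentre is lost (the target has none). The closest known reaction is the Danheiser benzannulation in its diazo ketone form, which turns unsaturated and heteroaryl α-diazo ketones with alkoxy- or silyloxyalkynes into resorcinol monoethers and fused hydroxy-heteroaromatics. The pattern needed (free OH on C5, ether on C7, hydrogen on C6 and C8) follows from the polarisation of the ynol ether and from the use of a terminal alkyne and of diazomethane; the silyl cap on O4' keeps a phenol from trapping the ketene, the new C5 hydroxyl is tied up in a hydrogen bond to C4=O, and the neutral medium below about 100 °C leaves the prenyl group alone.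

Step 10
Reactants: 26 5-hydroxy-3-methoxy-2-Ar-7-[2-(trimethylsilyl)ethoxy]chromen-4-one
Product: 27 dodoviscin J (5,7-dihydroxy-2-[4-hydroxy-3-methoxy-5-(3-methylbut-2-enyl)phenyl]-3-methoxychromen-4-one)
Conditions: TBAF (6 equiv), DMF, 0 → 50 °C; aq. NH4Cl
Reagents that add atoms: none
Why: fluoride-induced desilylation of the aryl TIPS ether and Peterson-type β-elimination of the 2-(trimethylsilyl)ethyl ether (loss of ethene): the O7 aryloxide is a vinylogous carboxylate and hence a good leaving group, so the ether should behave like a 2-silylethyl ester, and no acid is present that could close the freed 4'-OH onto the prenyl group.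

Compound list
1 | 4-bromo-2-methoxyphenol | COc1cc(Br)ccc1O | starting material
2 | 1-bromo-3-methylbut-2-ene (prenyl bromide) | CC(C)=CCBr | starting material
3 | sodium 4-bromo-2-methoxyphenoxide (not isolated) | COc1cc(Br)ccc1[O-].[Na+] | intermediate
4 | 4-bromo-2-methoxy-6-(3-methylbut-2-enyl)phenol | COc1cc(Br)cc(CC=C(C)C)c1O | intermediate
5 | [4-bromo-2-methoxy-6-(3-methylbut-2-enyl)phenoxy]triisopropylsilane | COc1cc(Br)cc(CC=C(C)C)c1O[Si](C(C)C)(C(C)C)C(C)C | intermediate
6 | comenic acid (5-hydroxy-4-oxo-4H-pyran-2-carboxylic acid) | O=C(O)c1cc(=O)c(O)co1 | starting material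
7 | 6-bromo-5-hydroxy-4-oxo-4H-pyran-2-carboxylic acid | O=C(O)c1cc(=O)c(O)c(Br)o1 | intermediate
8 | methyl 6-bromo-5-methoxy-4-oxo-4H-pyran-2-carboxylate | COC(=O)c1cc(=O)c(OC)c(Br)o1 | intermediate
9 | [3-methoxy-5-(3-methylbut-2-enyl)-4-(triisopropylsilyloxy)phenyl]lithium (not isolated) | [Li]c1cc(OC)c(O[Si](C(C)C)(C(C)C)C(C)C)c(CC=C(C)C)c1 | intermediate
10 | [3-methoxy-5-(3-methylbut-2-enyl)-4-(triisopropylsilyloxy)phenyl]zinc chloride (not isolated) | Cl[Zn]c1cc(OC)c(O[Si](C(C)C)(C(C)C)C(C)C)c(CC=C(C)C)c1 | intermediate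
11 | methyl 5-methoxy-6-[3-methoxy-5-(3-methylbut-2-enyl)-4-(triisopropylsilyloxy)phenyl]-4-oxo-4H-pyran-2-carboxylate | COC(=O)c1cc(=O)c(OC)c(-c2cc(OC)c(O[Si](C(C)C)(C(C)C)C(C)C)c(CC=C(C)C)c2)o1 | intermediate
12 | 5-methoxy-6-[3-methoxy-5-(3-methylbut-2-enyl)-4-(triisopropylsilyloxy)phenyl]-4-oxo-4H-pyran-2-carboxylic acid | OC(=O)c1cc(=O)c(OC)c(-c2cc(OC)c(O[Si](C(C)C)(C(C)C)C(C)C)c(CC=C(C)C)c2)o1 | intermediate
13 | ethyl carbonic anhydride of acid 12 (not isolated) | CCOC(=O)OC(=O)c1cc(=O)c(OC)c(-c2cc(OC)c(O[Si](C(C)C)(C(C)C)C(C)C)c(CC=C(C)C)c2)o1 | intermediate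
14 | 2-(diazoacetyl)-5-methoxy-6-[3-methoxy-5-(3-methylbut-2-enyl)-4-(triisopropylsilyloxy)phenyl]-4H-pyran-4-one | [N-]=[N+]=CC(=O)c1cc(=O)c(OC)c(-c2cc(OC)c(O[Si](C(C)C)(C(C)C)C(C)C)c(CC=C(C)C)c2)o1 | intermediate
15 | 2-(trimethylsilyl)ethanol | C[Si](C)(C)CCO | starting material
16 | trichloroethylene | ClC=C(Cl)Cl | starting material
17 | potassium 2-(trimethylsilyl)ethoxide (not isolated) | C[Si](C)(C)CC[O-].[K+] | intermediate
18 | (E)-[2-(1,2-dichloroethenyloxy)ethyl]trimethylsilane (geometry of no consequence, not isolated) | C[Si](C)(C)CCO/C(Cl)=C\Cl | intermediate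
19 | [2-(chloroethynyloxy)ethyl]trimethylsilane (not isolated) | C[Si](C)(C)CCOC#CCl | intermediate
20 | lithium [2-(trimethylsilyl)ethoxy]acetylide (not isolated) | [Li]C#COCC[Si](C)(C)C | intermediate
21 | [2-(ethynyloxy)ethyl]trimethylsilane | C#COCC[Si](C)(C)C | intermediate
22 | {5-methoxy-6-[3-methoxy-5-(3-methylbut-2-enyl)-4-(triisopropylsilyloxy)phenyl]-4-oxo-4H-pyran-2-yl}ketene (not isolated) | O=C=Cc1cc(=O)c(OC)c(-c2cc(OC)c(O[Si](C(C)C)(C(C)C)C(C)C)c(CC=C(C)C)c2)o1 | intermediate
23 | 4-{5-methoxy-6-[3-methoxy-5-(3-methylbut-2-enyl)-4-(triisopropylsilyloxy)phenyl]-4-oxo-4H-pyran-2-yl}-3-[2-(trimethylsilyl)ethoxy]cyclobut-2-en-1-one (racemic, not isolated) | O=C1C=C(OCC[Si](C)(C)C)C1c1cc(=O)c(OC)c(-c2cc(OC)c(O[Si](C(C)C)(C(C)C)C(C)C)c(CC=C(C)C)c2)o1 | intermediate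
24 | (E)-4-{5-methoxy-6-[3-methoxy-5-(3-methylbut-2-enyl)-4-(triisopropylsilyloxy)phenyl]-4-oxo-4H-pyran-2-yl}-3-[2-(trimethylsilyl)ethoxy]buta-1,3-dien-1-one (ketenyl group and pyranone cis, not isolated) | O=C=C/C(OCC[Si](C)(C)C)=C\c1cc(=O)c(OC)c(-c2cc(OC)c(O[Si](C(C)C)(C(C)C)C(C)C)c(CC=C(C)C)c2)o1 | intermediate
25 | 3-methoxy-2-[3-methoxy-5-(3-methylbut-2-enyl)-4-(triisopropylsilyloxy)phenyl]-7-[2-(trimethylsilyl)ethoxy]-4aH-chromene-4,5-dione (racemic, not isolated) | O=C1C=C(OCC[Si](C)(C)C)C=C2OC(-c3cc(OC)c(O[Si](C(C)C)(C(C)C)C(C)C)c(CC=C(C)C)c3)=C(OC)C(=O)C12 | intermediate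
26 | 5-hydroxy-3-methoxy-2-[3-methoxy-5-(3-methylbut-2-enyl)-4-(triisopropylsilyloxy)phenyl]-7-[2-(trimethylsilyl)ethoxy]chromen-4-one | COc1cc(-c2oc3cc(OCC[Si](C)(C)C)cc(O)c3c(=O)c2OC)cc(CC=C(C)C)c1O[Si](C(C)C)(C(C)C)C(C)C | intermediate
27 | dodoviscin J (achiral) | COc1cc(-c2oc3cc(O)cc(O)c3c(=O)c2OC)cc(CC=C(C)C)c1O | target

Total step count: 10. Longest linear sequence: 7 (steps 1, 2, 5, 6, 7, 9, 10).

Steps most likely to fail

Step 9 (key step). The aryl pyranone chromophore might be consumed by light in competition with the Wolff shift, or the ketene might dimerise before the alkyne captures it. The fallback sets out from 14 and returns at cyclobutenone 23, and so at 26. The Wolff shift would be run in the dark with silver benzoate (AgOCOPh, 10 mol %) and Et3N in THF/H2O below room temperature, giving the homologous {6-Ar-5-methoxy-4-oxo-4H-pyran-2-yl}acetic acid F1 (Arndt–Eistert homologation). 1-Chloro-N,N,2-trimethylprop-1-en-1-amine in CH2Cl2 would convert F1 into {6-Ar-5-methoxy-4-oxo-4H-pyran-2-yl}acetyl chloride F2 under neutral conditions. Slow addition of Et3N to F2 and 21 (5 equiv) in CH2Cl2 at 0 °C would generate ketene 22 by dehydrochlorination at low stationary concentration beside its trap. The resulting 23 would be heated in toluene as in step 9.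

Step 1. O-alkylation and dialkylation might outrun ortho-C-alkylation of the phenoxide. The fallback sets out from 1 and returns at 4. Allyl bromide and K2CO3 in acetone would give 1-(allyloxy)-4-bromo-2-methoxybenzene F3. Aromatic Claisen rearrangement in N,N-diethylaniline at 190 °C can only deliver the allyl group to the free ortho carbon, giving 2-allyl-4-bromo-6-methoxyphenol F4. Cross-metathesis of F4 in 2-methylbut-2-ene with RuCl2(=CHPh)(H2IMes)(PCy3) (second-generation Grubbs catalyst, 3 mol %) at rt would then turn allyl into prenyl.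

Step 5. The aryllithium might be quenched by proton transfer from the benzylic and allylic CH2 of the prenyl group, or transmetalation and coupling of the hindered, electron-rich zinc reagent might stall. The fallback sets out from 8 and returns at 11, with the prenyl group introduced after the biaryl bond. Suzuki coupling of 8 with commercial 2-methoxy-4-(4,4,5,5-tetramethyl-1,3,2-dioxaborolan-2-yl)phenol F5 (PdCl2(dppf), K3PO4, dioxane, 80 °C) would give methyl 6-(4-hydroxy-3-methoxyphenyl)-5-methoxy-4-oxo-4H-pyran-2-carboxylate F6. Its sodium phenoxide (NaH, toluene) would be C-prenylated with 2 at the only free ortho carbon, the para carbon now carrying the pyranone, giving methyl 6-[4-hydroxy-3-methoxy-5-(3-methylbut-2-enyl)phenyl]-5-methoxy-4-oxo-4H-pyran-2-carboxylate F7. Silylation as in step 2 would give 11.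

Further compounds
F1 | step 9 | {5-methoxy-6-[3-methoxy-5-(3-methylbut-2-enyl)-4-(triisopropylsilyloxy)phenyl]-4-oxo-4H-pyran-2-yl}acetic acid | OC(=O)Cc1cc(=O)c(OC)c(-c2cc(OC)c(O[Si](C(C)C)(C(C)C)C(C)C)c(CC=C(C)C)c2)o1
F2 | step 9 | {5-methoxy-6-[3-methoxy-5-(3-methylbut-2-enyl)-4-(triisopropylsilyloxy)phenyl]-4-oxo-4H-pyran-2-yl}acetyl chloride | ClC(=O)Cc1cc(=O)c(OC)c(-c2cc(OC)c(O[Si](C(C)C)(C(C)C)C(C)C)c(CC=C(C)C)c2)o1
F3 | step 1 | 1-(allyloxy)-4-bromo-2-methoxybenzene | C=CCOc1ccc(Br)cc1OC
F4 | step 1 | 2-allyl-4-bromo-6-methoxyphenol | C=CCc1cc(Br)cc(OC)c1O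
F5 | step 5 | 2-methoxy-4-(4,4,5,5-tetramethyl-1,3,2-dioxaborolan-2-yl)phenol | COc1cc(B2OC(C)(C)C(C)(C)O2)ccc1O
F6 | step 5 | methyl 6-(4-hydroxy-3-methoxyphenyl)-5-methoxy-4-oxo-4H-pyran-2-carboxylate | COC(=O)c1cc(=O)c(OC)c(-c2ccc(O)c(OC)c2)o1
F7 | step 5 | methyl 6-[4-hydroxy-3-methoxy-5-(3-methylbut-2-enyl)phenyl]-5-methoxy-4-oxo-4H-pyran-2-carboxylate | COC(=O)c1cc(=O)c(OC)c(-c2cc(OC)c(O)c(CC=C(C)C)c2)o1
A1 | direct plan | methyl vanillate (methyl 4-hydroxy-3-methoxybenzoate) | COC(=O)c1ccc(O)c(OC)c1
A2 | direct plan | methyl 4-hydroxy-3-methoxy-5-(3-methylbut-2-enyl)benzoate | COC(=O)c1cc(OC)c(O)c(CC=C(C)C)c1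
A3 | direct plan | methyl methoxyacetate | COCC(=O)OC
A4 | direct plan | methyl 2-methoxy-3-[3-methoxy-5-(3-methylbut-2-enyl)-4-(triisopropylsilyloxy)phenyl]-3-oxopropanoate (racemic) | COC(=O)C(OC)C(=O)c1cc(OC)c(O[Si](C(C)C)(C(C)C)C(C)C)c(CC=C(C)C)c1
A5 | direct plan | phloroglucinol | Oc1cc(O)cc(O)c1
A6 | direct plan | 5,7-dihydroxy-3-methoxy-2-[3-methoxy-5-(3-methylbut-2-enyl)-4-(triisopropylsilyloxy)phenyl]chromen-4-one | COc1cc(-c2oc3cc(O)cc(O)c3c(=O)c2OC)cc(CC=C(C)C)c1O[Si](C(C)C)(C(C)C)C(C)C
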